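## Analysis of the target

The target is a C19 isoprenoid chain, numbered from the ester carbon C1 to the terminal methyl C19, with methyl branches on C2, C6, C10, C14 and C18. An O–O bridge between C3 and C6 closes the only ring, a 1,2-dioxane (O–O, C3, C4, C5, C6). C14 carries a free tertiary hydroperoxide, C17=C18 is a trisubstituted olefin and C1 is a methyl ester.

There are five stereocentres. C2 (R), C3 (S) and C6 (R) sit at the ring: the propanoate arm on C3 is cis to the C6 methyl, and the C2 methyl is syn to the C3 oxygen in the zigzag. C10 (R) is an isolated methyl-bearing methine. C14 (R) is a fully substituted peroxy carbon. Three methylenes separate C10 from C6 on one side and from C14 on the other, so no centre can relay its configuration to the next.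

The sensitive groups are the two O–O bonds (phosphines, hydrides, metals with H2, strong base), the acidic and oxidising OOH, the C2–H/C3–O pair (base-induced retro-Michael opening of the ring) and the electron-rich C17=C18 olefin.

The hard part is the pair of tertiary carbon–peroxide stereocentres, C6 and C14, eight carbons apart. Neither can be made by direct SN2 displacement, and each must be set in the absolute sense.

The strategy rests on one feature. C6 and C14 each bear a methyl, a peroxy oxygen, an outward chain and an inward CH2 (C7, C13), and the two have the same spatial arrangement when viewed from C10. Each can therefore be the tertiary carbon of a trisubstituted epoxide (C6–C7, C13–C14) of one enantiomeric series, and the C6…C14 segment is a head-to-head pair of such units around C10.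

## Retrosynthetic reasoning

**24 ⇐ 23.** The last bond cut is the O–Si bond of a silyl peroxide on C14. The free hydroperoxide is the most reactive group in the molecule and is released only after every step that an OOH would not survive.

**23 ⇐ 22 ⇐ 21 ⇐ 20.** The C7 and C13 methylenes are traced back to secondary alcohols. Each is flanked by a fully substituted carbon (C6, C14), so dehydration can only run outward to C7=C8 and C12=C13, and the two olefins are then saturated by metal-free hydrogen transfer that leaves O–O bonds alone. These hydroxyls are the marks that the key step leaves behind. Only the C14 hydroperoxide of 20 needs a mask (21), because the C6 peroxide is already dialkyl.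

**20 ⇐ 19.** The O–C3 bond of the dioxane is cut in the retro-Michael sense, which uncovers the (E)-2-methyl enoate and a C6 hydroperoxide. The forward closure is 6-exo. It is placed directly after the key step so that the C7 carbinol is still on the C6 side chain: that branched arm is then clearly larger than the C6 methyl and should take the equatorial site in the chair, which fixes C3 relative to C6. C2 arises in the same step by protonation and is the weakest stereocentre of the plan.

**19 ⇐ 18 (key disconnection).** Both tertiary C–OO bonds (C6–O and C14–O) are cut together. A trisubstituted epoxide opens at its tertiary carbon with inversion under Lewis-acid perhydrolysis, so 18 carries the C6–C7 and C13–C14 epoxides. One operation then forms both peroxy stereocentres, and their configuration comes entirely from the epoxides. Cutting here removes every O–O bond from the route in a single retrosynthetic step, so all C–C bond formation can be done on peroxide-free material.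

**18 ⇐ 17 ⇐ 15 + 16.** The C11–C12 bond is cut as an olefin, made by Julia–Kocienski olefination of sulfone 15 with epoxy aldehyde 16 and then saturated. The cut falls next to the epoxide because the carbinol carbon of a Sharpless epoxy alcohol becomes the aldehyde, so the handle that directs the epoxidation is also the point of union.

**15 ⇐ 13 ⇐ 11 ⇐ 6 + 9.** The C8–C9 bond is cut in the same way, by a Wittig reaction between epoxy aldehyde 6 and the C9–C11 phosphonium salt 9. Salt 9 carries C10 from the chiral pool (7) and a silyl-protected C11 oxygen that later becomes the sulfone. The ester half is joined first so that the sulfide-to-sulfone oxidation (14 to 15) is run before the electron-rich C17=C18 olefin is present.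

**6 and 16 ⇐ 2 ⇐ 1.** Both epoxy aldehydes come from one epoxy alcohol, 2. Oxidation gives 16 directly. Ozonolysis and Wittig homologation turn the remote isopropylidene of 2 into the enoate of 5, and oxidation gives 6. One Sharpless epoxidation of 1 therefore fixes C6, C7, C13 and C14 of 18, and through them C6 and C14 of 24.

## Alternatives that were turned down

**Alternative 1:** The dioxane is cut at both C–O bonds (C3–O and C6–O) back to the acyclic (3E,5Z)-diene bis-silyl ether A1. Sensitised photo-oxygenation would add singlet oxygen suprafacially across its s-cis form to give the 3,6-dihydro-1,2-dioxine A2.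
- For it: the ring and its O–O bond form in one concerted step, the C3/C6 relationship follows from the olefin geometries, and C2 comes from the chiral pool. On C2 this is stronger than the chosen route, where C2 is set by protonation.
- Against it: the C5=C6 olefin is trisubstituted with allylic hydrogens on the C6 methyl and on C7, so the ene reaction competes. The (5Z) substituent points into the s-cis diene and slows the cycloaddition further. The facial bias must come from the single allylic centre C2. Afterwards C4=C5 has to be reduced and the whole C9–C19 chain, with C10 and a second, unrelated peroxidation at C14, built on a molecule that already holds a peroxide.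
- Comparison: the chosen strategy gives up pre-set C2. In return both tertiary peroxy carbons are set by one catalyst-controlled event, and the carbon skeleton is assembled convergently before any peroxide exists.

**Alternative 2:** The O–C6 bond is cut, leading back to the C3 hydroperoxide A3 that carries a 2,2-disubstituted oxetane (C6–O–C8). Under Lewis-acid activation the hydroperoxide would attack the tertiary oxetane carbon with inversion and close the dioxane alcohol A4.
- For it: the closure is intramolecular and stereospecific at C6, C2 and C3 are fixed beforehand, and the freed C8 hydroxyl is a handle for chain extension. For the ring stereocentres this is at least as strong as the chosen route and stronger at C2.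
- Against it: A3 needs a configurationally defined secondary hydroperoxide next to C2, which must itself come from a displacement in which elimination competes. The enantiopure oxetane needs its own sequence, and the vinyl group must later be cleaved oxidatively to C1 in the presence of the peroxide. The route solves only the ring: C9–C19 and the C14 hydroperoxide still need base-mediated couplings on a dioxane and a second peroxide-forming step.
- Comparison: the chosen route takes on more risk at C2 and C3. It handles C6 and C14 with one reagent and one source of chirality, and it is shorter overall.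

**Alternative 3:** The C8=C9 and C11=C12 bonds are cut around C10. In one flask the linchpin A8 (sulfone at C9, phosphonium at C11) would olefinate the tail aldehyde A7 through its ylide and the dioxane aldehyde A6 through its sulfone anion, giving the diene A5.
- For it: the union is the most convergent of all, and every stereocentre, including C2 and C3, arrives finished in a fragment. In convergence and in the number of operations after coupling it is stronger than the chosen route.
- Against it: A6 and A7 are β-peroxy aldehydes, so enolisation under the basic olefination conditions expels the peroxide. A8 must differentiate two carbanion sites three atoms apart. Each peroxide fragment needs its own enantioselective peroxide synthesis, so the hard problem is met twice by different chemistry.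
- Comparison: the chosen route keeps the linchpin idea at C8/C9 and C11/C12 but uses robust epoxy aldehydes, and introduces both peroxides afterwards in one step. It pays with five finishing steps after the key step.

Key step: step 14

Remarks on the chemistry:
- Chain atoms are numbered C1 (ester carbon) to C19; the methyls on C2, C6, C10, C14 and C18 are substituents.
- (2R)-3-Bromo-2-methylpropan-1-ol (7) is taken as a commercial chiral-pool building block.
- The olefins made in steps 6, 12 and 17 are saturated in the following step, so their E/Z ratio does not matter; the expected major isomer is drawn.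

## Route

Step 1
Reactants: 1 geraniol
Product: 2 [(2R,3R)-3-methyl-3-(4-methylpent-3-en-1-yl)oxiran-2-yl]methanol
Conditions: Ti(OiPr)4 (cat.), D-(−)-diethyl tartrate (cat.), t-BuOOH, 4 Å molecular sieves, CH2Cl2, −20 °C
Reagents that add atoms: tert-butyl hydroperoxide, CC(C)(C)OO
Why: Sharpless asymmetric epoxidation: the allylic hydroxyl binds the titanium–tartrate catalyst, which delivers oxygen only to the C2=C3 olefin and, with the D-(−)-tartrate, to the face that gives the (2R,3R)-epoxide; the remote olefin has no directing group and is not touched.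

Step 2
Reactants: 2 [(2R,3R)-3-methyl-3-(4-methylpent-3-en-1-yl)oxiran-2-yl]methanol
Product: 5 methyl (2E)-5-[(2R,3R)-3-(hydroxymethyl)-2-methyloxiran-2-yl]-2-methylpent-2-enoate, via ozonide 3 (not isolated), via epoxy aldehyde 4 (not isolated)
Conditions: O3, CH2Cl2, −78 °C; PPh3, −78 °C → rt; then Ph3P=C(CH3)CO2CH3, rt
Reagents that add atoms: methyl 2-(triphenyl-λ5-phosphanylidene)propanoate, COC(=O)C(C)=P(c1ccccc1)(c1ccccc1)c1ccccc1
Why: Ozonolysis cleaves the only olefin, PPh3 reduces ozonide 3 to aldehyde 4, and the ester-stabilised ylide converts 4 in the same flask into the (E)-2-methyl enoate (Wittig reaction, E by equilibration of the oxaphosphetane); the epoxide and the free hydroxyl are inert to all three reagents.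

Step 3
Reactants: 5 methyl (2E)-5-[(2R,3R)-3-(hydroxymethyl)-2-methyloxiran-2-yl]-2-methylpent-2-enoate
Product: 6 methyl (2E)-5-[(2R,3S)-3-formyl-2-methyloxiran-2-yl]-2-methylpent-2-enoate
Conditions: Dess–Martin periodinane, NaHCO3, CH2Cl2, 0 °C → rt
Reagents that add atoms: none
Why: Dess–Martin oxidation of the primary carbinol under bicarbonate buffer gives the α,β-epoxy aldehyde without acid or base that could open the epoxide; the change of descriptor at the ring CH is only a change of priorities.

Step 4
Reactants: 7 (2R)-3-bromo-2-methylpropan-1-ol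
Product: 8 [(2R)-3-bromo-2-methylpropoxy](tert-butyl)dimethylsilane
Conditions: TBSCl, imidazole, CH2Cl2, 0 °C → rt
Reagents that add atoms: tert-butyldimethylsilyl chloride, CC(C)(C)[Si](C)(C)Cl
Why: Standard silylation of a primary alcohol; the ether keeps a free hydroxyl away from the vinyl epoxide that forms in step 6.

Step 5
Reactants: 8 [(2R)-3-bromo-2-methylpropoxy](tert-butyl)dimethylsilane
Product: 9 {(2R)-3-[(tert-butyldimethylsilyl)oxy]-2-methylpropyl}triphenylphosphonium bromide
Conditions: PPh3, MeCN, 85 °C (sealed)
Reagents that add atoms: triphenylphosphine, c1ccc(cc1)P(c1ccccc1)c1ccccc1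
Why: SN2 quaternisation of the phosphine by the primary bromide; the stereocentre is one carbon away and is not involved.

Step 6
Reactants: 9 {(2R)-3-[(tert-butyldimethylsilyl)oxy]-2-methylpropyl}triphenylphosphonium bromide; 6 methyl (2E)-5-[(2R,3S)-3-formyl-2-methyloxiran-2-yl]-2-methylpent-2-enoate
Product: 11 methyl (2E)-5-[(2R,3R)-3-{(1Z,3S)-4-[(tert-butyldimethylsilyl)oxy]-3-methylbut-1-en-1-yl}-2-methyloxiran-2-yl]-2-methylpent-2-enoate, via ylide 10 (not isolated)
Conditions: 9, NaN(SiMe3)2, THF, −78 → 0 °C; then 6, −78 °C → rt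
Reagents that add atoms: none
Why: Wittig reaction of the non-stabilised ylide 10 with the epoxy aldehyde forms C8=C9 (mainly Z); at −78 °C the ylide adds to the aldehyde far faster than to the ester or the epoxide, and olefination of α,β-epoxy aldehydes of this kind is well established.

Step 7
Reactants: 11 methyl (2E)-5-[(2R,3R)-3-{(1Z,3S)-4-[(tert-butyldimethylsilyl)oxy]-3-methylbut-1-en-1-yl}-2-methyloxiran-2-yl]-2-methylpent-2-enoate
Product: 12 methyl (2E)-5-[(2R,3R)-3-{(3S)-4-[(tert-butyldimethylsilyl)oxy]-3-methylbutyl}-2-methyloxiran-2-yl]-2-methylpent-2-enoate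
Conditions: 2-nitrobenzenesulfonyl hydrazide, Et3N, CH2Cl2, rt
Reagents that add atoms: none
Why: Diimide reduction: concerted syn transfer of H2 to the 1,2-disubstituted olefin, which reacts much faster than the trisubstituted enoate; no metal is present, so the allylic epoxide is not hydrogenolysed.

Step 8
Reactants: 12 methyl (2E)-5-[(2R,3R)-3-{(3S)-4-[(tert-butyldimethylsilyl)oxy]-3-methylbutyl}-2-methyloxiran-2-yl]-2-methylpent-2-enoate
Product: 13 methyl (2E)-5-[(2R,3R)-3-[(3S)-4-hydroxy-3-methylbutyl]-2-methyloxiran-2-yl]-2-methylpent-2-enoate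
Conditions: Bu4NF, AcOH, THF, 0 °C → rt
Reagents that add atoms: none
Why: Fluoride cleavage of the silyl ether; the acetic acid buffer keeps the liberated alcohol from attacking the epoxide as its alkoxide.

Step 9
Reactants: 13 methyl (2E)-5-[(2R,3R)-3-[(3S)-4-hydroxy-3-methylbutyl]-2-methyloxiran-2-yl]-2-methylpent-2-enoate
Product: 14 methyl (2E)-2-methyl-5-[(2R,3R)-2-methyl-3-{(3S)-3-methyl-4-[(1-phenyl-1H-tetrazol-5-yl)sulfanyl]butyl}oxiran-2-yl]pent-2-enoate
Conditions: 1-phenyl-1H-tetrazole-5-thiol, PPh3, DIAD, THF, 0 °C → rt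
Reagents that add atoms: 1-phenyl-1H-tetrazole-5-thiol, Sc1nnnn1-c1ccccc1
Why: Mitsunobu thioetherification: the primary alkoxyphosphonium is displaced by the acidic thiol at CH2, so C10 is untouched; epoxide and enoate tolerate the neutral redox pair.

Step 10
Reactants: 14 methyl (2E)-2-methyl-5-[(2R,3R)-2-methyl-3-{(3S)-3-methyl-4-[(1-phenyl-1H-tetrazol-5-yl)sulfanyl]butyl}oxiran-2-yl]pent-2-enoate
Product: 15 methyl (2E)-2-methyl-5-[(2R,3R)-2-methyl-3-{(3S)-3-methyl-4-[(1-phenyl-1H-tetrazol-5-yl)sulfonyl]butyl}oxiran-2-yl]pent-2-enoate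
Conditions: m-CPBA (3 equiv), NaHCO3, CH2Cl2, 0 °C → rt
Reagents that add atoms: 3-chloroperoxybenzoic acid, OOC(=O)c1cccc(Cl)c1
Why: Peracid oxidation of the sulfide to the sulfone; the only olefin present is the electron-poor enoate, which a peracid does not epoxidise at a useful rate, and the buffer protects the epoxide.

Step 11
Reactants: 2 [(2R,3R)-3-methyl-3-(4-methylpent-3-en-1-yl)oxiran-2-yl]methanol
Product: 16 (2S,3R)-3-methyl-3-(4-methylpent-3-en-1-yl)oxirane-2-carbaldehyde
Conditions: Dess–Martin periodinane, NaHCO3, CH2Cl2, 0 °C → rt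
Reagents that add atoms: none
Why: Same buffered Dess–Martin oxidation as in step 3; the trisubstituted olefin is inert to the reagent.

Step 12
Reactants: 15 methyl (2E)-2-methyl-5-[(2R,3R)-2-methyl-3-{(3S)-3-methyl-4-[(1-phenyl-1H-tetrazol-5-yl)sulfonyl]butyl}oxiran-2-yl]pent-2-enoate; 16 (2S,3R)-3-methyl-3-(4-methylpent-3-en-1-yl)oxirane-2-carbaldehyde
Product: 17 methyl (2E,6R,7R,10S,11E,13R,14R)-6,7:13,14-diepoxy-2,6,10,14,18-pentamethylnonadeca-2,11,17-trienoate
Conditions: KN(SiMe3)2 added to 15 + 16, DME, −78 °C → rt
Reagents that add atoms: none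
Why: Julia–Kocienski olefination: the sulfonyl carbanion adds to the aldehyde, and Smiles rearrangement with loss of SO2 and the tetrazololate gives C11=C12; base is added to the mixture of both partners so that the carbanion is trapped by the aldehyde before it can attack the enoate or the C6–C7 epoxide.

Step 13
Reactants: 17 methyl (2E,6R,7R,10S,11E,13R,14R)-6,7:13,14-diepoxy-2,6,10,14,18-pentamethylnonadeca-2,11,17-trienoate
Product: 18 methyl (2E,6R,7R,10R,13R,14R)-6,7:13,14-diepoxy-2,6,10,14,18-pentamethylnonadeca-2,17-dienoate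
Conditions: 2-nitrobenzenesulfonyl hydrazide, Et3N, CH2Cl2, rt
Reagents that add atoms: none
Why: Diimide reduction of the single disubstituted olefin; the two trisubstituted olefins (enoate and C17=C18) react much more slowly and both epoxides survive. The descriptor at C10 changes only because the priorities change.

Step 14
Reactants: 18 methyl (2E,6R,7R,10R,13R,14R)-6,7:13,14-diepoxy-2,6,10,14,18-pentamethylnonadeca-2,17-dienoate
Product: 19 methyl (2E,6S,7R,10R,13R,14S)-6,14-dihydroperoxy-7,13-dihydroxy-2,6,10,14,18-pentamethylnonadeca-2,17-dienoate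
Conditions: MoO2(acac)2 (cat.), anhydrous H2O2 in Et2O (excess), 0 °C → rt
Reagents that add atoms: hydrogen peroxide, OO
Why: MoO2(acac)2 exchanges its ligands for peroxide and the resulting Lewis-acidic hexavalent molybdenum centre binds an epoxide oxygen, which lengthens the C–O bond to the carbon that best carries positive charge, the tertiary C6 or C14. H2O2 then attacks that carbon from the side opposite the departing oxygen, in a borderline SN2 opening that inverts C6 and C14 and leaves C7 and C13 unchanged as secondary alcohols. The closest known reaction is the molybdenum-catalysed perhydrolysis of trisubstituted epoxides in ethereal H2O2 to β-hydroxy hydroperoxides; here it is run at two such epoxides, which are six atoms apart and react independently. No ring closes. The two new peroxy stereocentres are controlled only by the epoxide configurations set in step 1, transmitted through inversion. The step needs tertiary over secondary attack, which trisubstitution secures, and clean inversion, which the large excess of a strong α-nucleophile favours over ionisation. It also needs chemoselectivity: the enoate is too electron-poor to react, water is excluded to avoid diols, and the electron-rich C17=C18 olefin is the one site that may be oxidised slowly, so the reaction is stopped as soon as the second epoxide is consumed.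

Step 15
Reactants: 19 methyl (2E,6S,7R,10R,13R,14S)-6,14-dihydroperoxy-7,13-dihydroxy-2,6,10,14,18-pentamethylnonadeca-2,17-dienoate
Product: 20 methyl (2R)-2-[(3S,6S)-6-[(1R,4R,7R,8S)-8-hydroperoxy-1,7-dihydroxy-4,8,12-trimethyltridec-11-en-1-yl]-6-methyl-1,2-dioxan-3-yl]propanoate
Conditions: Et2NH (cat.), CF3CH2OH, rt, dilute
Reagents that add atoms: none
Why: Intramolecular peroxy-Michael addition (6-exo-trig) of the C6 hydroperoxide to the enoate, a known closure of 1,2-dioxanes; in the chair transition state the enoate arm at C3 and the branched C7 carbinol chain at C6 should both be equatorial with the C6 methyl axial, which gives the target's C3 configuration. C2 is fixed by protonation (anti addition across the (E)-olefin would give the required 2,3-syn isomer) and is under weak control, so the (2R) isomer is separated from its C2 epimer; the C14 hydroperoxide has no acceptor within reach.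

Step 16
Reactants: 20 methyl (2R)-2-[(3S,6S)-6-[(1R,4R,7R,8S)-8-hydroperoxy-1,7-dihydroxy-4,8,12-trimethyltridec-11-en-1-yl]-6-methyl-1,2-dioxan-3-yl]propanoate
Product: 21 methyl (2R)-2-[(3S,6S)-6-[(1R,4S,7R,8S)-8-[(tert-butyldimethylsilyl)peroxy]-1,7-dihydroxy-4,8,12-trimethyltridec-11-en-1-yl]-6-methyl-1,2-dioxan-3-yl]propanoate
Conditions: TBSCl (1.1 equiv), imidazole, DMF, −20 → 0 °C
Reagents that add atoms: tert-butyldimethylsilyl chloride, CC(C)(C)[Si](C)(C)Cl
Why: O-silylation of the hydroperoxide: the OOH is the most acidic O–H and its terminal oxygen is unhindered, whereas both carbinols are secondary and flanked by fully substituted carbons, so one equivalent of the bulky chloride should react at OOH only. The C10 descriptor changes through priorities, not geometry.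

Step 17
Reactants: 21 methyl (2R)-2-[(3S,6S)-6-[(1R,4S,7R,8S)-8-[(tert-butyldimethylsilyl)peroxy]-1,7-dihydroxy-4,8,12-trimethyltridec-11-en-1-yl]-6-methyl-1,2-dioxan-3-yl]propanoate
Product: 22 methyl (2R)-2-[(3S,6S)-6-[(1E,4S,6E,8S)-8-[(tert-butyldimethylsilyl)peroxy]-4,8,12-trimethyltrideca-1,6,11-trien-1-yl]-6-methyl-1,2-dioxan-3-yl]propanoate
Conditions: Martin sulfurane, Ph2S[OC(CF3)2Ph]2 (3 equiv), CH2Cl2, 0 °C → rt
Reagents that add atoms: none
Why: Martin sulfurane dehydration: each carbinol exchanges onto sulfur and the alkoxysulfonium undergoes E2 loss at room temperature; C6 and C14 carry no hydrogen, so elimination can only give C7=C8 and C12=C13, and the near-neutral medium spares the ester, C2 and both peroxides.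

Step 18
Reactants: 22 methyl (2R)-2-[(3S,6S)-6-[(1E,4S,6E,8S)-8-[(tert-butyldimethylsilyl)peroxy]-4,8,12-trimethyltrideca-1,6,11-trien-1-yl]-6-methyl-1,2-dioxan-3-yl]propanoate
Product: 23 methyl (2R)-2-[(3S,6R)-6-[(4S,8R)-8-[(tert-butyldimethylsilyl)peroxy]-4,8,12-trimethyltridec-11-en-1-yl]-6-methyl-1,2-dioxan-3-yl]propanoate
Conditions: 2-nitrobenzenesulfonyl hydrazide, Et3N, CH2Cl2, rt, in portions
Reagents that add atoms: none
Why: Diimide reduction, the standard way to saturate olefins beside O–O bonds; the two disubstituted olefins are reduced ahead of trisubstituted C17=C18, and the reagent is added in portions and stopped when they are consumed.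

Step 19
Reactants: 23 methyl (2R)-2-[(3S,6R)-6-[(4S,8R)-8-[(tert-butyldimethylsilyl)peroxy]-4,8,12-trimethyltridec-11-en-1-yl]-6-methyl-1,2-dioxan-3-yl]propanoate
Product: 24 methyl (2R)-2-[(3S,6R)-6-[(4R,8R)-8-hydroperoxy-4,8,12-trimethyltridec-11-en-1-yl]-6-methyl-1,2-dioxan-3-yl]propanoate
Conditions: HF·pyridine, pyridine, THF, 0 °C
Reagents that add atoms: none
Why: Fluoride cleavage of the silyl peroxide under mildly acidic, non-basic conditions, which cannot open the dioxane by retro-Michael reaction or epimerise C2.

## Compound list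

1 | geraniol, (2E)-3,7-dimethylocta-2,6-dien-1-ol | CC(C)=CCC/C(C)=C/CO | starting material
2 | [(2R,3R)-3-methyl-3-(4-methylpent-3-en-1-yl)oxiran-2-yl]methanol | CC(C)=CCC[C@@]1(C)O[C@@H]1CO | intermediate
3 | [(2R,3R)-3-[2-(5,5-dimethyl-1,2,4-trioxolan-3-yl)ethyl]-3-methyloxiran-2-yl]methanol (ozonide, both epimers at the trioxolane carbon) | CC1(C)OOC(CC[C@@]2(C)O[C@@H]2CO)O1 | intermediate
4 | 3-[(2R,3R)-3-(hydroxymethyl)-2-methyloxiran-2-yl]propanal | O=CCC[C@@]1(C)O[C@@H]1CO | intermediate
5 | methyl (2E)-5-[(2R,3R)-3-(hydroxymethyl)-2-methyloxiran-2-yl]-2-methylpent-2-enoate | COC(=O)/C(C)=C/CC[C@@]1(C)O[C@@H]1CO | intermediate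
6 | methyl (2E)-5-[(2R,3S)-3-formyl-2-methyloxiran-2-yl]-2-methylpent-2-enoate | COC(=O)/C(C)=C/CC[C@@]1(C)O[C@@H]1C=O | intermediate
7 | (2R)-3-bromo-2-methylpropan-1-ol | C[C@H](CO)CBr | starting material
8 | [(2R)-3-bromo-2-methylpropoxy](tert-butyl)dimethylsilane | C[C@H](CO[Si](C)(C)C(C)(C)C)CBr | intermediate
9 | {(2R)-3-[(tert-butyldimethylsilyl)oxy]-2-methylpropyl}triphenylphosphonium bromide | C[C@H](CO[Si](C)(C)C(C)(C)C)C[P+](c1ccccc1)(c1ccccc1)c1ccccc1.[Br-] | intermediate
10 | tert-butyldimethyl{[(2R)-2-methyl-3-(triphenyl-λ5-phosphanylidene)propyl]oxy}silane (ylide) | C[C@H](CO[Si](C)(C)C(C)(C)C)C=P(c1ccccc1)(c1ccccc1)c1ccccc1 | intermediate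
11 | methyl (2E)-5-[(2R,3R)-3-{(1Z,3S)-4-[(tert-butyldimethylsilyl)oxy]-3-methylbut-1-en-1-yl}-2-methyloxiran-2-yl]-2-methylpent-2-enoate | COC(=O)/C(C)=C/CC[C@@]1(C)O[C@@H]1/C=C\[C@H](C)CO[Si](C)(C)C(C)(C)C | intermediate
12 | methyl (2E)-5-[(2R,3R)-3-{(3S)-4-[(tert-butyldimethylsilyl)oxy]-3-methylbutyl}-2-methyloxiran-2-yl]-2-methylpent-2-enoate | COC(=O)/C(C)=C/CC[C@@]1(C)O[C@@H]1CC[C@H](C)CO[Si](C)(C)C(C)(C)C | intermediate
13 | methyl (2E)-5-[(2R,3R)-3-[(3S)-4-hydroxy-3-methylbutyl]-2-methyloxiran-2-yl]-2-methylpent-2-enoate | COC(=O)/C(C)=C/CC[C@@]1(C)O[C@@H]1CC[C@H](C)CO | intermediate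
14 | methyl (2E)-2-methyl-5-[(2R,3R)-2-methyl-3-{(3S)-3-methyl-4-[(1-phenyl-1H-tetrazol-5-yl)sulfanyl]butyl}oxiran-2-yl]pent-2-enoate | COC(=O)/C(C)=C/CC[C@@]1(C)O[C@@H]1CC[C@H](C)CSc1nnnn1-c1ccccc1 | intermediate
15 | methyl (2E)-2-methyl-5-[(2R,3R)-2-methyl-3-{(3S)-3-methyl-4-[(1-phenyl-1H-tetrazol-5-yl)sulfonyl]butyl}oxiran-2-yl]pent-2-enoate | COC(=O)/C(C)=C/CC[C@@]1(C)O[C@@H]1CC[C@H](C)CS(=O)(=O)c1nnnn1-c1ccccc1 | intermediate
16 | (2S,3R)-3-methyl-3-(4-methylpent-3-en-1-yl)oxirane-2-carbaldehyde | CC(C)=CCC[C@@]1(C)O[C@@H]1C=O | intermediate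
17 | methyl (2E,6R,7R,10S,11E,13R,14R)-6,7:13,14-diepoxy-2,6,10,14,18-pentamethylnonadeca-2,11,17-trienoate | COC(=O)/C(C)=C/CC[C@@]1(C)O[C@@H]1CC[C@H](C)/C=C/[C@H]1O[C@]1(C)CCC=C(C)C | intermediate
18 | methyl (2E,6R,7R,10R,13R,14R)-6,7:13,14-diepoxy-2,6,10,14,18-pentamethylnonadeca-2,17-dienoate | COC(=O)/C(C)=C/CC[C@@]1(C)O[C@@H]1CC[C@H](C)CC[C@H]1O[C@]1(C)CCC=C(C)C | intermediate
19 | methyl (2E,6S,7R,10R,13R,14S)-6,14-dihydroperoxy-7,13-dihydroxy-2,6,10,14,18-pentamethylnonadeca-2,17-dienoate | COC(=O)/C(C)=C/CC[C@](C)(OO)[C@H](O)CC[C@H](C)CC[C@@H](O)[C@@](C)(OO)CCC=C(C)C | intermediate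
20 | methyl (2R)-2-[(3S,6S)-6-[(1R,4R,7R,8S)-8-hydroperoxy-1,7-dihydroxy-4,8,12-trimethyltridec-11-en-1-yl]-6-methyl-1,2-dioxan-3-yl]propanoate | COC(=O)[C@H](C)[C@@H]1CC[C@@](C)([C@H](O)CC[C@H](C)CC[C@@H](O)[C@](C)(CCC=C(C)C)OO)OO1 | intermediate
21 | methyl (2R)-2-[(3S,6S)-6-[(1R,4S,7R,8S)-8-[(tert-butyldimethylsilyl)peroxy]-1,7-dihydroxy-4,8,12-trimethyltridec-11-en-1-yl]-6-methyl-1,2-dioxan-3-yl]propanoate | COC(=O)[C@H](C)[C@@H]1CC[C@@](C)([C@H](O)CC[C@H](C)CC[C@@H](O)[C@](C)(CCC=C(C)C)OO[Si](C)(C)C(C)(C)C)OO1 | intermediate
22 | methyl (2R)-2-[(3S,6S)-6-[(1E,4S,6E,8S)-8-[(tert-butyldimethylsilyl)peroxy]-4,8,12-trimethyltrideca-1,6,11-trien-1-yl]-6-methyl-1,2-dioxan-3-yl]propanoate | COC(=O)[C@H](C)[C@@H]1CC[C@@](C)(/C=C/C[C@H](C)C/C=C/[C@](C)(CCC=C(C)C)OO[Si](C)(C)C(C)(C)C)OO1 | intermediate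
23 | methyl (2R)-2-[(3S,6R)-6-[(4S,8R)-8-[(tert-butyldimethylsilyl)peroxy]-4,8,12-trimethyltridec-11-en-1-yl]-6-methyl-1,2-dioxan-3-yl]propanoate | COC(=O)[C@H](C)[C@@H]1CC[C@@](C)(CCC[C@H](C)CCC[C@](C)(CCC=C(C)C)OO[Si](C)(C)C(C)(C)C)OO1 | intermediate
24 | methyl (2R)-2-[(3S,6R)-6-[(4R,8R)-8-hydroperoxy-4,8,12-trimethyltridec-11-en-1-yl]-6-methyl-1,2-dioxan-3-yl]propanoate | COC(=O)[C@H](C)[C@@H]1CC[C@@](C)(CCC[C@H](C)CCC[C@](C)(CCC=C(C)C)OO)OO1 | target

## Step count and least certain steps

Total: 19 steps. Longest linear sequence: 16 steps (1, 2, 3, 6, 7, 8, 9, 10, 12, 13, 14, 15, 16, 17, 18, 19 from geraniol). Thirteen steps lead to the bis-epoxide 18, and five follow the key step.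

**Step 14 (key step).** Two independent openings must both run cleanly, so any leakage is compounded. The likely failures are ionisation at a tertiary carbon instead of backside attack (erosion of the inversion, or a hydride shift to a ketone), capture of adventitious water, and slow oxygen transfer from peroxomolybdenum species or from the product hydroperoxides to C17=C18 during the time the second opening needs.

The fallback gives up the twin opening and opens the epoxides one at a time, the first on a substrate that has no electron-rich olefin. It sets out from sulfone 15 and returns at 20.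
- The same MoO2(acac)2/H2O2 conditions on 15 give methyl (2E,6S,7R,10S)-6-hydroperoxy-7-hydroxy-2,6,10-trimethyl-11-[(1-phenyl-1H-tetrazol-5-yl)sulfonyl]undec-2-enoate F1.
- Et2NH in CF3CH2OH closes the dioxane to the hydroxy sulfone methyl (2R)-2-[(3S,6S)-6-{(1R,4S)-1-hydroxy-4-methyl-5-[(1-phenyl-1H-tetrazol-5-yl)sulfonyl]pentyl}-6-methyl-1,2-dioxan-3-yl]propanoate F2.
- Et3SiOTf and 2,6-lutidine cap the C7 hydroxyl as the triethylsilyl ether of F2, F3, so that no alkoxide can form next to the peroxide.
- Julia–Kocienski olefination of F3 with 16 gives the (E)-olefin with the tail epoxide, the C11=C12 olefin of the triethylsilyl ether series F4. Here the dioxane ester meets the amide base, which is this fallback's own weak point.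
- Diimide saturates F4 to the mono-epoxide triethylsilyl ether F5.
- A single perhydrolysis gives the C14 hydroperoxide, the 1-O-triethylsilyl ether of 20, F6, and HF·pyridine removes the silyl ether to give 20.

**Step 15.** Protonation of the ester enolate next to the ring may be unselective or may favour the wrong face, and the chair preference that sets C3 may be only moderate. The result would be a mixture of diastereomers, most seriously at C2.

The fallback replaces kinetic protonation by an equilibration loop. It sets out from 19 and returns at 20. The unwanted isomer, methyl (2S)-2-[(3S,6S)-6-[(1R,4R,7R,8S)-8-hydroperoxy-1,7-dihydroxy-4,8,12-trimethyltridec-11-en-1-yl]-6-methyl-1,2-dioxan-3-yl]propanoate F7, is separated and treated with a stronger amidine base in CF3CH2OH. That reopens the ring by β-elimination to the peroxide anion of 19, which closes again, and 20 is harvested from each pass.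

**Step 17.** Ligand exchange at the two hindered carbinols may be slow. Alternatively the activated C7 or C13 may ionise with participation of the neighbouring peroxide oxygen, leading to a 1,2-shift or C–C fragmentation instead of E2 loss toward C8 and C12.

The fallback removes the hydroxyls by a radical path that forms no olefins. It sets out from 21 and returns at 23, bypassing 22 and step 18. PhOC(S)Cl, pyridine and DMAP convert 21 into the bis(O-phenyl thionocarbonate) of 21, F8. Barton–McCombie reduction with Bu3SnH at high concentration and a low-temperature azo initiator gives 23. The hydrogen transfer must outrun the known closure of β-peroxyalkyl radicals onto the O–O bond, which is why the stannane is used concentrated.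

**Step 12.** The sulfonyl carbanion may be diverted by γ-deprotonation or conjugate addition at the enoate, or by attack on the C6–C7 epoxide five atoms away, and the epoxy aldehyde may decompose under the amide base.

The fallback exchanges the sulfone for a phosphonium ylide, which is less basic toward the ester. It sets out from 13 and returns at 18.
- Appel iodination (I2, PPh3, imidazole) gives methyl (2E)-5-[(2R,3R)-3-[(3S)-4-iodo-3-methylbutyl]-2-methyloxiran-2-yl]-2-methylpent-2-enoate F9.
- PPh3 in MeCN with NaHCO3 at 80 °C gives the corresponding triphenylphosphonium iodide F10.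
- NaN(SiMe3)2 and then 16 give the (11Z)-isomer of 17, F11, which step 13 reduces to 18.

## Further compounds

F1 | step 14 | methyl (2E,6S,7R,10S)-6-hydroperoxy-7-hydroxy-2,6,10-trimethyl-11-[(1-phenyl-1H-tetrazol-5-yl)sulfonyl]undec-2-enoate | COC(=O)/C(C)=C/CC[C@](C)(OO)[C@H](O)CC[C@H](C)CS(=O)(=O)c1nnnn1-c1ccccc1
F2 | step 14 | methyl (2R)-2-[(3S,6S)-6-{(1R,4S)-1-hydroxy-4-methyl-5-[(1-phenyl-1H-tetrazol-5-yl)sulfonyl]pentyl}-6-methyl-1,2-dioxan-3-yl]propanoate | COC(=O)[C@H](C)[C@@H]1CC[C@@](C)([C@H](O)CC[C@H](C)CS(=O)(=O)c2nnnn2-c2ccccc2)OO1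
F3 | step 14 | triethylsilyl ether of F2 at the C7 hydroxyl | COC(=O)[C@H](C)[C@@H]1CC[C@@](C)([C@H](O[Si](CC)(CC)CC)CC[C@H](C)CS(=O)(=O)c2nnnn2-c2ccccc2)OO1
F4 | step 14 | methyl (2R)-2-[(3S,6S)-6-{(1R,4S,5E)-4-methyl-6-[(2R,3R)-3-methyl-3-(4-methylpent-3-en-1-yl)oxiran-2-yl]-1-[(triethylsilyl)oxy]hex-5-en-1-yl}-6-methyl-1,2-dioxan-3-yl]propanoate | COC(=O)[C@H](C)[C@@H]1CC[C@@](C)([C@H](O[Si](CC)(CC)CC)CC[C@H](C)/C=C/[C@H]2O[C@]2(C)CCC=C(C)C)OO1
F5 | step 14 | methyl (2R)-2-[(3S,6S)-6-{(1R,4R)-4-methyl-6-[(2R,3R)-3-methyl-3-(4-methylpent-3-en-1-yl)oxiran-2-yl]-1-[(triethylsilyl)oxy]hexyl}-6-methyl-1,2-dioxan-3-yl]propanoate | COC(=O)[C@H](C)[C@@H]1CC[C@@](C)([C@H](O[Si](CC)(CC)CC)CC[C@H](C)CC[C@H]2O[C@]2(C)CCC=C(C)C)OO1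
F6 | step 14 | methyl (2R)-2-[(3S,6S)-6-{(1R,4R,7R,8S)-8-hydroperoxy-7-hydroxy-4,8,12-trimethyl-1-[(triethylsilyl)oxy]tridec-11-en-1-yl}-6-methyl-1,2-dioxan-3-yl]propanoate | COC(=O)[C@H](C)[C@@H]1CC[C@@](C)([C@H](O[Si](CC)(CC)CC)CC[C@H](C)CC[C@@H](O)[C@](C)(CCC=C(C)C)OO)OO1
F7 | step 15 | methyl (2S)-2-[(3S,6S)-6-[(1R,4R,7R,8S)-8-hydroperoxy-1,7-dihydroxy-4,8,12-trimethyltridec-11-en-1-yl]-6-methyl-1,2-dioxan-3-yl]propanoate | COC(=O)[C@@H](C)[C@@H]1CC[C@@](C)([C@H](O)CC[C@H](C)CC[C@@H](O)[C@](C)(CCC=C(C)C)OO)OO1
F8 | step 17 | methyl (2R)-2-[(3S,6S)-6-{(1R,4S,7R,8S)-8-[(tert-butyldimethylsilyl)peroxy]-4,8,12-trimethyl-1,7-bis[(phenoxycarbonothioyl)oxy]tridec-11-en-1-yl}-6-methyl-1,2-dioxan-3-yl]propanoate | COC(=O)[C@H](C)[C@@H]1CC[C@@](C)([C@H](OC(=S)Oc2ccccc2)CC[C@H](C)CC[C@@H](OC(=S)Oc2ccccc2)[C@](C)(CCC=C(C)C)OO[Si](C)(C)C(C)(C)C)OO1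
F9 | step 12 | methyl (2E)-5-[(2R,3R)-3-[(3S)-4-iodo-3-methylbutyl]-2-methyloxiran-2-yl]-2-methylpent-2-enoate | COC(=O)/C(C)=C/CC[C@@]1(C)O[C@@H]1CC[C@H](C)CI
F10 | step 12 | {(2S)-4-[(2R,3R)-3-[(3E)-5-methoxy-4-methyl-5-oxopent-3-en-1-yl]-3-methyloxiran-2-yl]-2-methylbutyl}triphenylphosphonium iodide | COC(=O)/C(C)=C/CC[C@@]1(C)O[C@@H]1CC[C@H](C)C[P+](c2ccccc2)(c2ccccc2)c2ccccc2.[I-]
F11 | step 12 | methyl (2E,6R,7R,10S,11Z,13R,14R)-6,7:13,14-diepoxy-2,6,10,14,18-pentamethylnonadeca-2,11,17-trienoate | COC(=O)/C(C)=C/CC[C@@]1(C)O[C@@H]1CC[C@H](C)/C=C\[C@H]1O[C@]1(C)CCC=C(C)C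
A1 | alternative 1 | (3E,5Z)-diene bis-silyl ether, C1–C8 with C2 as in the target | CC(C)(C)[Si](c1ccccc1)(c1ccccc1)OC[C@H](C)/C=C/C=C(/C)CCO[Si](C)(C)C(C)(C)C
A2 | alternative 1 | 3,6-dihydro-1,2-dioxine with C2, C3 and C6 as in the target | CC(C)(C)[Si](c1ccccc1)(c1ccccc1)OC[C@H](C)[C@@H]1C=C[C@@](C)(CCO[Si](C)(C)C(C)(C)C)OO1
A3 | alternative 2 | C3 hydroperoxide carrying the 2-methyloxetane (C6–O–C8) | C=C[C@H](C)[C@@H](OO)CC[C@]1(C)CCO1
A4 | alternative 2 | 1,2-dioxane with C2, C3 and C6 as in the target, vinyl as latent C1 and a free C8 alcohol | C=C[C@H](C)[C@@H]1CC[C@@](C)(CCO)OO1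
A5 | alternative 3 | C1–C19 skeleton with C8=C9 and C11=C12 olefins and the C14 peroxyketal | COC(=O)[C@H](C)[C@@H]1CC[C@@](C)(CC=C[C@H](C)C=CC[C@](C)(CCC=C(C)C)OOC(C)(C)OC)OO1
A6 | alternative 3 | dioxane C8 aldehyde | COC(=O)[C@H](C)[C@@H]1CC[C@@](C)(CC=O)OO1
A7 | alternative 3 | tail C12 aldehyde with the C14 peroxyketal | O=CC[C@](C)(CCC=C(C)C)OOC(C)(C)OC
A8 | alternative 3 | C9–C11 linchpin, tetrazolyl sulfone at C9 and triphenylphosphonium bromide at C11 | O=S(=O)(C[C@H](C)C[P+](c1ccccc1)(c1ccccc1)c1ccccc1)c1nnnn1-c1ccccc1.[Br-]
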